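**Strategy.** Atoms are numbered along the target SMILES (ring A = C4–C5–C6–C7–C9–C21; lactone ring B = C4–O20–C18–C9–C21). The route rests on cutting C9–C7. C9 is a fully substituted carbon alpha to the C18 carbonyl and sits beside the methyl-bearing C7, which is what a [3,3] shift of an allyl ester enolate produces. One Ireland–Claisen rearrangement of a propenyl δ-lactone makes C9–C7, closes ring A and sets C9 and C7 from the C5 carbinol centre. The precursor is a tetrahydropyran-2-one with the (E)-propenyl group at C5, a triethylsilyl ether at C4, the benzyloxypropyl chain at C21 and the silyloxyethyl chain at C9. Ring B is closed later by isopropenyl addition to a C4 ketone.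

Key step: step 10

Remark on the chemistry: atom labels such as C9 or C21 always refer to the target SMILES numbering above. The Luche reduction (step 6) is assumed to give mainly the 4,5-cis alcohol, as expected for hydride attack anti to the C5 substituent of a nearly planar keto lactone.

**Step 1**
Reactants: 1 furan-2-carbaldehyde (furfural); 2 prop-1-yn-1-ylmagnesium bromide
Product: 3 rac-1-(furan-2-yl)but-2-yn-1-ol
Conditions: THF, 0 °C → rt; aq NH4Cl
Reagents that add atoms: none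
Why: Grignard 1,2-addition of the alkynyl nucleophile to the aldehyde gives the racemic propargylic furyl carbinol that carries the future C5–C8 unit.

**Step 2**
Reactants: 3 rac-1-(furan-2-yl)but-2-yn-1-ol
Product: 4 (S)-1-(furan-2-yl)but-2-yn-1-ol
Conditions: Ti(OiPr)4 (cat.), D-(−)-diisopropyl tartrate (cat.), t-BuOOH (0.6 equiv), 4 Å molecular sieves, CH2Cl2, −20 °C
Reagents that add atoms: none
Why: Sharpless kinetic resolution of a 2-furylcarbinol, in which the titanium D-tartrate complex should oxidise the furan of the (R)-enantiomer much faster, so the (S)-alcohol (future C5) is recovered; the alkyne, unlike an alkene, offers no second oxidation site.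

**Step 3**
Reactants: 4 (S)-1-(furan-2-yl)but-2-yn-1-ol
Product: 5 (S,E)-1-(furan-2-yl)but-2-en-1-ol
Conditions: NaAlH2(OCH2CH2OCH3)2, THF, 0 °C → rt
Reagents that add atoms: none
Why: Trans-hydroalumination of the propargylic alkoxide followed by protonolysis gives the (E)-allylic alcohol without touching the carbinol centre.

**Step 4**
Reactants: 5 (S,E)-1-(furan-2-yl)but-2-en-1-ol
Product: 6 (2S)-6-hydroxy-2-[(E)-prop-1-enyl]-2H-pyran-3(6H)-one (both anomers)
Conditions: N-bromosuccinimide, NaHCO3, THF/H2O (4:1), 0 °C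
Reagents that add atoms: water, O
Why: Achmatowicz rearrangement, in which oxidation of the electron-rich furan and hydrolysis give an ene-dione that closes to the pyranone hemiacetal; the carbinol centre is carried over unchanged as C5 and the less nucleophilic propenyl group should be left alone at 0 °C.

**Step 5**
Reactants: 6 (2S)-6-hydroxy-2-[(E)-prop-1-enyl]-2H-pyran-3(6H)-one
Product: 7 (6S)-6-[(E)-prop-1-enyl]-2H-pyran-2,5(6H)-dione
Conditions: CrO3, H2SO4, acetone, 0 °C, short contact; used at once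
Reagents that add atoms: none
Why: Jones oxidation of the lactol to the lactone, kept cold and brief to limit enolisation at the acidic C5–H.

**Step 6**
Reactants: 7 (6S)-6-[(E)-prop-1-enyl]-2H-pyran-2,5(6H)-dione
Product: 8 (5S,6S)-5-hydroxy-6-[(E)-prop-1-enyl]-5,6-dihydro-2H-pyran-2-one
Conditions: NaBH4, CeCl3·7H2O, MeOH/CH2Cl2, −78 °C
Reagents that add atoms: none
Why: Luche 1,2-reduction, in which hydride should attack the ketone on the face opposite the neighbouring propenyl group, making the new C4 hydroxyl cis to it.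

**Step 7**
Reactants: 8 (5S,6S)-5-hydroxy-6-[(E)-prop-1-enyl]-5,6-dihydro-2H-pyran-2-one
Product: 9 (5S,6S)-6-[(E)-prop-1-enyl]-5-(triethylsilyloxy)-5,6-dihydro-2H-pyran-2-one
Conditions: Et3SiOTf, 2,6-lutidine, CH2Cl2, −78 °C
Reagents that add atoms: triethylsilyl trifluoromethanesulfonate, CC[Si](CC)(CC)OS(=O)(=O)C(F)(F)F
Why: Silylation with a silyl triflate and a hindered base protects the base-sensitive γ-hydroxy enoate without elimination, and the triethylsilyl group can later be removed beside the tert-butyldiphenylsilyl ether.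

**Step 8**
Reactants: 9 (5S,6S)-6-[(E)-prop-1-enyl]-5-(triethylsilyloxy)-5,6-dihydro-2H-pyran-2-one; 10 1-(benzyloxy)-3-bromopropane
Product: 13 (4R,5S,6S)-4-[3-(benzyloxy)propyl]-6-[(E)-prop-1-enyl]-5-(triethylsilyloxy)tetrahydro-2H-pyran-2-one, via Grignard reagent 11 (not isolated), via silyl ketene acetal 12 (not isolated)
Conditions: 10, Mg, THF, rt; then CuBr·SMe2 (cat.), Me3SiCl, 9, THF, −78 °C; aq NH4Cl at −78 °C
Reagents that add atoms: none
Why: Copper-catalysed, Me3SiCl-accelerated conjugate addition of the Grignard reagent, which enters C21 anti to the pseudo-axial C4 silyl ether and therefore trans to the C5 propenyl group; the cold aqueous quench hydrolyses ketene acetal 12 before it can rearrange.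

**Step 9**
Reactants: 13 (4R,5S,6S)-4-[3-(benzyloxy)propyl]-6-[(E)-prop-1-enyl]-5-(triethylsilyloxy)tetrahydro-2H-pyran-2-one; 14 tert-butyl(2-iodoethoxy)diphenylsilane
Product: 15 (3R,4R,5S,6S)-4-[3-(benzyloxy)propyl]-3-[2-(tert-butyldiphenylsilyloxy)ethyl]-6-[(E)-prop-1-enyl]-5-(triethylsilyloxy)tetrahydro-2H-pyran-2-one
Conditions: LiN(iPr)2, THF, −78 °C; then 14, HMPA, −78 → −30 °C
Reagents that add atoms: none
Why: Alkylation of the lithium lactone enolate with a primary iodide in THF/HMPA, expected to occur trans to the C21 chain, although the C9 configuration is irrelevant because C9 becomes trigonal in step 10.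

**Step 10**
Reactants: 15 (3R,4R,5S,6S)-4-[3-(benzyloxy)propyl]-3-[2-(tert-butyldiphenylsilyloxy)ethyl]-6-[(E)-prop-1-enyl]-5-(triethylsilyloxy)tetrahydro-2H-pyran-2-one
Product: 18 (1R,2R,5R,6R)-6-[3-(benzyloxy)propyl]-1-[2-(tert-butyldiphenylsilyloxy)ethyl]-2-methyl-5-(triethylsilyloxy)cyclohex-3-ene-1-carboxylic acid, via trimethylsilyl ketene acetal 16 (not isolated), via trimethylsilyl ester 17 (not isolated)
Conditions: Me3SiCl/Et3N, LiN(iPr)2, THF, −78 °C → rt; toluene, 110 °C; then THF/H2O, AcOH (pH 4–5), 0 °C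
Reagents that add atoms: none
Why: Deprotonation at C9 and O-silylation give the endocyclic ketene acetal 16, whose C9=C18–O–C5–C6=C7 array undergoes a thermal [3,3]-sigmatropic shift (Ireland–Claisen rearrangement of a lactone silyl ketene acetal, a known ring-contracting route from alkenyl lactones to cycloalkene carboxylic acids), and mild hydrolysis of silyl ester 17 releases acid 18. Ring A closes by suprafacial pericyclic formation of the C9–C7 bond while the C5–O bond of the lactone breaks; because C4–C21 links C5 to C9, the six-atom array can only adopt a boat, bicyclo[2.2.2]octane-like geometry. C9 is controlled by the C5 carbinol centre, since the tethered propenyl group can reach only the ketene-acetal face on its own side of the ring, which places C18 cis to the C21 chain. C7 is controlled by the (E)-alkene geometry within that boat, which turns the methyl group to the C18 side. The step needs complete facial and boat-over-chair selectivity, both enforced by the ring; the ketene acetal is endocyclic and has only one geometry, and either C9 epimer of 15 converges on 16.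

**Step 11**
Reactants: 18 (1R,2R,5R,6R)-6-[3-(benzyloxy)propyl]-1-[2-(tert-butyldiphenylsilyloxy)ethyl]-2-methyl-5-(triethylsilyloxy)cyclohex-3-ene-1-carboxylic acid
Product: 19 (1R,2R,5R,6R)-6-[3-(benzyloxy)propyl]-1-[2-(tert-butyldiphenylsilyloxy)ethyl]-5-hydroxy-2-methylcyclohex-3-ene-1-carboxylic acid
Conditions: AcOH/THF/H2O (3:1:1), rt
Reagents that add atoms: none
Why: Acid-catalysed solvolysis cleaves the secondary triethylsilyl ether far faster than the primary tert-butyldiphenylsilyl ether, and the freed C4 hydroxyl is trans to C18 and cannot lactonise.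

**Step 12**
Reactants: 19 (1R,2R,5R,6R)-6-[3-(benzyloxy)propyl]-1-[2-(tert-butyldiphenylsilyloxy)ethyl]-5-hydroxy-2-methylcyclohex-3-ene-1-carboxylic acid
Product: 20 (1R,2R,6R)-6-[3-(benzyloxy)propyl]-1-[2-(tert-butyldiphenylsilyloxy)ethyl]-2-methyl-5-oxocyclohex-3-ene-1-carboxylic acid
Conditions: Dess–Martin periodinane, CH2Cl2, 0 °C → rt
Reagents that add atoms: none
Why: Dess–Martin oxidation of the allylic alcohol to the enone removes the C4 carbinol centre under non-basic conditions, so C21 (next to the ketone) and C7 are not epimerised; C4 is oxidised while C24 is still a benzyl ether, so no C4-hydroxy/C24-ester lactone can form later.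

**Step 13**
Reactants: 20 (1R,2R,6R)-6-[3-(benzyloxy)propyl]-1-[2-(tert-butyldiphenylsilyloxy)ethyl]-2-methyl-5-oxocyclohex-3-ene-1-carboxylic acid
Product: 21 (1R,2R,6R)-1-[2-(tert-butyldiphenylsilyloxy)ethyl]-6-(3-hydroxypropyl)-2-methyl-5-oxocyclohexane-1-carboxylic acid
Conditions: H2 (1 atm), 10% Pd on carbon (Pd/C), EtOAc, rt
Reagents that add atoms: none
Why: Heterogeneous hydrogenation saturates the conjugated C5=C6 bond and hydrogenolyses the benzyl ether in one operation, creating no stereocentre and leaving ketone, acid and silyl ether untouched.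

**Step 14**
Reactants: 21 (1R,2R,6R)-1-[2-(tert-butyldiphenylsilyloxy)ethyl]-6-(3-hydroxypropyl)-2-methyl-5-oxocyclohexane-1-carboxylic acid
Product: 22 (1R,2R,6R)-6-(2-carboxyethyl)-1-[2-(tert-butyldiphenylsilyloxy)ethyl]-2-methyl-5-oxocyclohexane-1-carboxylic acid
Conditions: TEMPO (cat.), PhI(OAc)2, MeCN/H2O (1:1), rt
Reagents that add atoms: water, O
Why: Oxoammonium (TEMPO/PhI(OAc)2) oxidation takes the primary alcohol through the aldehyde hydrate to the carboxylic acid without affecting the ketone or the silyl ether.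

**Step 15**
Reactants: 22 (1R,2R,6R)-6-(2-carboxyethyl)-1-[2-(tert-butyldiphenylsilyloxy)ethyl]-2-methyl-5-oxocyclohexane-1-carboxylic acid
Product: 23 methyl (1R,2R,6R)-1-[2-(tert-butyldiphenylsilyloxy)ethyl]-6-(3-methoxy-3-oxopropyl)-2-methyl-5-oxocyclohexane-1-carboxylate
Conditions: Me3SiCHN2, MeOH/toluene (1:3), 0 °C → rt
Reagents that add atoms: (trimethylsilyl)diazomethane, C[Si](C)(C)C=[N+]=[N-]
Why: O-methylation of both acids by diazomethane released in situ is insensitive to the hindrance at C18 and needs no base, so the C21 centre next to the ketone is preserved.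

**Step 16**
Reactants: 23 methyl (1R,2R,6R)-1-[2-(tert-butyldiphenylsilyloxy)ethyl]-6-(3-methoxy-3-oxopropyl)-2-methyl-5-oxocyclohexane-1-carboxylate; 24 prop-1-en-2-ylmagnesium bromide
Product: 26 methyl 3-[(1R,2R,5S,8R)-1-[2-(tert-butyldiphenylsilyloxy)ethyl]-2-methyl-7-oxo-5-(prop-1-en-2-yl)-6-oxabicyclo[3.2.1]octan-8-yl]propanoate, via tertiary alkoxide 25 (not isolated)
Conditions: 24, CeCl3 (anhydrous), THF, −78 °C; then 23, −78 → 0 °C
Reagents that add atoms: none
Why: The weakly basic organocerium reagent should add to the ketone in preference to the esters (organocerium 1,2-addition) from the equatorial direction, anti to the axial C18 ester on the 1,3-related carbon, so the new C4 alkoxide is axial and cis to C18 and closes ring B by intramolecular transesterification, which fixes C4.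

**Step 17**
Reactants: 26 methyl 3-[(1R,2R,5S,8R)-1-[2-(tert-butyldiphenylsilyloxy)ethyl]-2-methyl-7-oxo-5-(prop-1-en-2-yl)-6-oxabicyclo[3.2.1]octan-8-yl]propanoate
Product: 27 methyl 3-[(1R,2R,5S,8R)-1-(2-hydroxyethyl)-2-methyl-7-oxo-5-(prop-1-en-2-yl)-6-oxabicyclo[3.2.1]octan-8-yl]propanoate
Conditions: HF·pyridine, pyridine, THF, 0 °C → rt; used directly
Reagents that add atoms: none
Why: Fluoride cleavage of the primary silyl ether under buffered, non-basic conditions, chosen so that the freed hydroxyl is not driven into acyl transfer onto the hindered C18 lactone carbonyl.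

**Step 18**
Reactants: 27 methyl 3-[(1R,2R,5S,8R)-1-(2-hydroxyethyl)-2-methyl-7-oxo-5-(prop-1-en-2-yl)-6-oxabicyclo[3.2.1]octan-8-yl]propanoate
Product: 28 methyl 3-[(1R,2R,5S,8R)-1-(2-iodoethyl)-2-methyl-7-oxo-5-(prop-1-en-2-yl)-6-oxabicyclo[3.2.1]octan-8-yl]propanoate
Conditions: I2, PPh3, imidazole, CH2Cl2, 0 °C
Reagents that add atoms: iodine, II
Why: Appel-type iodination converts the primary alcohol to the iodide by SN2 displacement of the oxyphosphonium group under mild conditions.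

**Step 19**
Reactants: 29 3-bromodihydrofuran-2(3H)-one; 30 benzenethiol
Product: 31 3-(phenylsulfanyl)dihydrofuran-2(3H)-one
Conditions: Et3N, CH2Cl2, 0 °C → rt
Reagents that add atoms: none
Why: SN2 displacement of the activated α-bromide by the thiolate gives the sulfur-substituted lactone used as the butenolide carrier.

**Step 20**
Reactants: 28 methyl 3-[(1R,2R,5S,8R)-1-(2-iodoethyl)-2-methyl-7-oxo-5-(prop-1-en-2-yl)-6-oxabicyclo[3.2.1]octan-8-yl]propanoate; 31 3-(phenylsulfanyl)dihydrofuran-2(3H)-one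
Product: 32 methyl 3-[(1R,2R,5S,8R)-2-methyl-7-oxo-1-[2-(2-oxo-3-(phenylsulfanyl)tetrahydrofuran-3-yl)ethyl]-5-(prop-1-en-2-yl)-6-oxabicyclo[3.2.1]octan-8-yl]propanoate (both epimers at the sulfur-bearing carbon)
Conditions: 31, LiN(SiMe3)2, THF, −78 °C; then 28, HMPA, −78 °C → rt
Reagents that add atoms: none
Why: Alkylation of the sulfur-stabilised lactone enolate with the primary iodide forms C11–C12; the soft enolate should spare the methyl ester and the non-enolisable bridged lactone, and the new centre is erased in step 21.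

**Step 21**
Reactants: 32 methyl 3-[(1R,2R,5S,8R)-2-methyl-7-oxo-1-[2-(2-oxo-3-(phenylsulfanyl)tetrahydrofuran-3-yl)ethyl]-5-(prop-1-en-2-yl)-6-oxabicyclo[3.2.1]octan-8-yl]propanoate
Product: 34 methyl 3-[(1R,2R,5S,8R)-2-methyl-7-oxo-1-[2-(2-oxo-2,5-dihydrofuran-3-yl)ethyl]-5-(prop-1-en-2-yl)-6-oxabicyclo[3.2.1]octan-8-yl]propanoate (target), via sulfoxide 33 (not isolated)
Conditions: 3-chloroperoxybenzoic acid (1.0 equiv), CH2Cl2, −78 → 0 °C; then toluene, 110 °C
Reagents that add atoms: none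
Why: Sulfide oxidation followed by thermal syn-elimination of the sulfoxide toward the ring methylene gives the endocyclic C12=C13 butenolide; at −78 °C the peracid should oxidise sulfur much faster than the isopropenyl alkene.

**Compound list**

1 | furan-2-carbaldehyde | O=Cc1ccco1 | starting material
2 | prop-1-yn-1-ylmagnesium bromide | CC#C[Mg]Br | starting material
3 | rac-1-(furan-2-yl)but-2-yn-1-ol | CC#CC(O)c1ccco1 | intermediate
4 | (S)-1-(furan-2-yl)but-2-yn-1-ol | CC#C[C@@H](c1ccco1)O | intermediate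
5 | (S,E)-1-(furan-2-yl)but-2-en-1-ol | C/C=C/[C@@H](c1ccco1)O | intermediate
6 | (2S)-6-hydroxy-2-[(E)-prop-1-enyl]-2H-pyran-3(6H)-one | C/C=C/[C@@H]1OC(O)C=CC1=O | intermediate
7 | (6S)-6-[(E)-prop-1-enyl]-2H-pyran-2,5(6H)-dione | C/C=C/[C@@H]1OC(=O)C=CC1=O | intermediate
8 | (5S,6S)-5-hydroxy-6-[(E)-prop-1-enyl]-5,6-dihydro-2H-pyran-2-one | C/C=C/[C@@H]1OC(=O)C=C[C@@H]1O | intermediate
9 | (5S,6S)-6-[(E)-prop-1-enyl]-5-(triethylsilyloxy)-5,6-dihydro-2H-pyran-2-one | C/C=C/[C@@H]1OC(=O)C=C[C@@H]1O[Si](CC)(CC)CC | intermediate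
10 | 1-(benzyloxy)-3-bromopropane | BrCCCOCc1ccccc1 | starting material
11 | [3-(benzyloxy)propyl]magnesium bromide | Br[Mg]CCCOCc1ccccc1 | intermediate
12 | (4R,5S,6S)-4-[3-(benzyloxy)propyl]-6-[(E)-prop-1-enyl]-5-(triethylsilyloxy)-2-(trimethylsilyloxy)-5,6-dihydro-4H-pyran | C/C=C/[C@@H]1OC(O[Si](C)(C)C)=C[C@@H](CCCOCc2ccccc2)[C@@H]1O[Si](CC)(CC)CC | intermediate
13 | (4R,5S,6S)-4-[3-(benzyloxy)propyl]-6-[(E)-prop-1-enyl]-5-(triethylsilyloxy)tetrahydro-2H-pyran-2-one | C/C=C/[C@@H]1OC(=O)C[C@@H](CCCOCc2ccccc2)[C@@H]1O[Si](CC)(CC)CC | intermediate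
14 | tert-butyl(2-iodoethoxy)diphenylsilane | CC(C)(C)[Si](OCCI)(c1ccccc1)c1ccccc1 | starting material
15 | (3R,4R,5S,6S)-4-[3-(benzyloxy)propyl]-3-[2-(tert-butyldiphenylsilyloxy)ethyl]-6-[(E)-prop-1-enyl]-5-(triethylsilyloxy)tetrahydro-2H-pyran-2-one | C/C=C/[C@@H]1OC(=O)[C@H](CCO[Si](c2ccccc2)(c2ccccc2)C(C)(C)C)[C@@H](CCCOCc2ccccc2)[C@@H]1O[Si](CC)(CC)CC | intermediate
16 | (4R,5S,6S)-4-[3-(benzyloxy)propyl]-3-[2-(tert-butyldiphenylsilyloxy)ethyl]-6-[(E)-prop-1-enyl]-5-(triethylsilyloxy)-2-(trimethylsilyloxy)-5,6-dihydro-4H-pyran | C/C=C/[C@@H]1OC(O[Si](C)(C)C)=C(CCO[Si](c2ccccc2)(c2ccccc2)C(C)(C)C)[C@@H](CCCOCc2ccccc2)[C@@H]1O[Si](CC)(CC)CC | intermediate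
17 | trimethylsilyl (1R,2R,5R,6R)-6-[3-(benzyloxy)propyl]-1-[2-(tert-butyldiphenylsilyloxy)ethyl]-2-methyl-5-(triethylsilyloxy)cyclohex-3-ene-1-carboxylate | C[Si](C)(C)OC(=O)[C@]1(CCO[Si](c2ccccc2)(c2ccccc2)C(C)(C)C)[C@H](C)C=C[C@@H](O[Si](CC)(CC)CC)[C@@H]1CCCOCc1ccccc1 | intermediate
18 | (1R,2R,5R,6R)-6-[3-(benzyloxy)propyl]-1-[2-(tert-butyldiphenylsilyloxy)ethyl]-2-methyl-5-(triethylsilyloxy)cyclohex-3-ene-1-carboxylic acid | OC(=O)[C@]1(CCO[Si](c2ccccc2)(c2ccccc2)C(C)(C)C)[C@H](C)C=C[C@@H](O[Si](CC)(CC)CC)[C@@H]1CCCOCc1ccccc1 | intermediate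
19 | (1R,2R,5R,6R)-6-[3-(benzyloxy)propyl]-1-[2-(tert-butyldiphenylsilyloxy)ethyl]-5-hydroxy-2-methylcyclohex-3-ene-1-carboxylic acid | OC(=O)[C@]1(CCO[Si](c2ccccc2)(c2ccccc2)C(C)(C)C)[C@H](C)C=C[C@@H](O)[C@@H]1CCCOCc1ccccc1 | intermediate
20 | (1R,2R,6R)-6-[3-(benzyloxy)propyl]-1-[2-(tert-butyldiphenylsilyloxy)ethyl]-2-methyl-5-oxocyclohex-3-ene-1-carboxylic acid | OC(=O)[C@]1(CCO[Si](c2ccccc2)(c2ccccc2)C(C)(C)C)[C@H](C)C=CC(=O)[C@@H]1CCCOCc1ccccc1 | intermediate
21 | (1R,2R,6R)-1-[2-(tert-butyldiphenylsilyloxy)ethyl]-6-(3-hydroxypropyl)-2-methyl-5-oxocyclohexane-1-carboxylic acid | OC(=O)[C@]1(CCO[Si](c2ccccc2)(c2ccccc2)C(C)(C)C)[C@H](C)CCC(=O)[C@@H]1CCCO | intermediate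
22 | (1R,2R,6R)-6-(2-carboxyethyl)-1-[2-(tert-butyldiphenylsilyloxy)ethyl]-2-methyl-5-oxocyclohexane-1-carboxylic acid | OC(=O)[C@]1(CCO[Si](c2ccccc2)(c2ccccc2)C(C)(C)C)[C@H](C)CCC(=O)[C@@H]1CCC(=O)O | intermediate
23 | methyl (1R,2R,6R)-1-[2-(tert-butyldiphenylsilyloxy)ethyl]-6-(3-methoxy-3-oxopropyl)-2-methyl-5-oxocyclohexane-1-carboxylate | COC(=O)[C@]1(CCO[Si](c2ccccc2)(c2ccccc2)C(C)(C)C)[C@H](C)CCC(=O)[C@@H]1CCC(=O)OC | intermediate
24 | prop-1-en-2-ylmagnesium bromide | C=C(C)[Mg]Br | starting material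
25 | methyl (1R,2R,5S,6R)-1-[2-(tert-butyldiphenylsilyloxy)ethyl]-5-hydroxy-6-(3-methoxy-3-oxopropyl)-2-methyl-5-(prop-1-en-2-yl)cyclohexane-1-carboxylate, formed as its alkoxide | C=C(C)[C@]1(O)CC[C@@H](C)[C@@](CCO[Si](c2ccccc2)(c2ccccc2)C(C)(C)C)(C(=O)OC)[C@H]1CCC(=O)OC | intermediate
26 | methyl 3-[(1R,2R,5S,8R)-1-[2-(tert-butyldiphenylsilyloxy)ethyl]-2-methyl-7-oxo-5-(prop-1-en-2-yl)-6-oxabicyclo[3.2.1]octan-8-yl]propanoate | C=C(C)[C@@]12CC[C@@H](C)[C@@](CCO[Si](c3ccccc3)(c3ccccc3)C(C)(C)C)(C(=O)O1)[C@H]2CCC(=O)OC | intermediate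
27 | methyl 3-[(1R,2R,5S,8R)-1-(2-hydroxyethyl)-2-methyl-7-oxo-5-(prop-1-en-2-yl)-6-oxabicyclo[3.2.1]octan-8-yl]propanoate | C=C(C)[C@@]12CC[C@@H](C)[C@@](CCO)(C(=O)O1)[C@H]2CCC(=O)OC | intermediate
28 | methyl 3-[(1R,2R,5S,8R)-1-(2-iodoethyl)-2-methyl-7-oxo-5-(prop-1-en-2-yl)-6-oxabicyclo[3.2.1]octan-8-yl]propanoate | C=C(C)[C@@]12CC[C@@H](C)[C@@](CCI)(C(=O)O1)[C@H]2CCC(=O)OC | intermediate
29 | 3-bromodihydrofuran-2(3H)-one | BrC1CCOC1=O | starting material
30 | benzenethiol | Sc1ccccc1 | starting material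
31 | 3-(phenylsulfanyl)dihydrofuran-2(3H)-one | O=C1OCCC1Sc1ccccc1 | intermediate
32 | methyl 3-[(1R,2R,5S,8R)-2-methyl-7-oxo-1-[2-(2-oxo-3-(phenylsulfanyl)tetrahydrofuran-3-yl)ethyl]-5-(prop-1-en-2-yl)-6-oxabicyclo[3.2.1]octan-8-yl]propanoate | C=C(C)[C@@]12CC[C@@H](C)[C@@](CCC3(Sc4ccccc4)CCOC3=O)(C(=O)O1)[C@H]2CCC(=O)OC | intermediate
33 | methyl 3-[(1R,2R,5S,8R)-2-methyl-7-oxo-1-[2-(2-oxo-3-(phenylsulfinyl)tetrahydrofuran-3-yl)ethyl]-5-(prop-1-en-2-yl)-6-oxabicyclo[3.2.1]octan-8-yl]propanoate | C=C(C)[C@@]12CC[C@@H](C)[C@@](CCC3(S(=O)c4ccccc4)CCOC3=O)(C(=O)O1)[C@H]2CCC(=O)OC | intermediate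
34 | methyl 3-[(1R,2R,5S,8R)-2-methyl-7-oxo-1-[2-(2-oxo-2,5-dihydrofuran-3-yl)ethyl]-5-(prop-1-en-2-yl)-6-oxabicyclo[3.2.1]octan-8-yl]propanoate | C=C(C)[C@@]12CC[C@@H](C)[C@@](CCC3=CCOC3=O)(C(=O)O1)[C@H]2CCC(=O)OC | target

**Step count and risks**

Total step count: 21 (step 19 is a one-step side branch). Longest linear sequence: 20 steps (steps 1–18, 20 and 21).

Steps most likely to fail:

1. Step 10. Enolisation of the crowded tertiary C9–H may be incomplete or followed by C-silylation, and the congested boat transition state leading to a quaternary centre may be outpaced by thermal decomposition of the ketene acetal. The fallback sets out from 13 and returns at 18, running the rearrangement one step earlier on the less crowded lactone. Enolisation and silylation of 13 (LiN(iPr)2, Me3SiCl/Et3N, THF, −78 °C) regenerate ketene acetal 12, which has a hydrogen at C9. Heating in toluene should give trimethylsilyl (1R,2R,5R,6R)-6-[3-(benzyloxy)propyl]-2-methyl-5-(triethylsilyloxy)cyclohex-3-ene-1-carboxylate F1 and, after mild hydrolysis, (1R,2R,5R,6R)-6-[3-(benzyloxy)propyl]-2-methyl-5-(triethylsilyloxy)cyclohex-3-ene-1-carboxylic acid F2. The quaternary centre is then made by a carboxylic acid dianion alkylation of F2 (2 equiv LiN(iPr)2, THF/HMPA, 0 °C) with iodide 14. The electrophile should enter planar C9 opposite the two flanking cis substituents (C7 methyl and C21 chain), which gives acid 18.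

2. Step 16. The new C4 alkoxide may close onto the C24 ester (δ-lactone) in competition with the wanted closure onto C18, and the reagent may not fully distinguish ketone from esters. The fallback sets out from 21 and returns at 26, introducing the C24 ester only after ring B exists. Acid 21 is methylated at C18 (Me3SiCHN2) to methyl (1R,2R,6R)-1-[2-(tert-butyldiphenylsilyloxy)ethyl]-6-(3-hydroxypropyl)-2-methyl-5-oxocyclohexane-1-carboxylate F3. Oxidation (TEMPO, PhI(OAc)2, MeCN/H2O) gives methyl (1R,2R,6R)-6-(2-carboxyethyl)-1-[2-(tert-butyldiphenylsilyloxy)ethyl]-2-methyl-5-oxocyclohexane-1-carboxylate F4. Excess isopropenylcerium reagent, toward which the carboxylate is inert, adds to the ketone to give methyl (1R,2R,5S,6R)-6-(2-carboxyethyl)-1-[2-(tert-butyldiphenylsilyloxy)ethyl]-5-hydroxy-2-methyl-5-(prop-1-en-2-yl)cyclohexane-1-carboxylate F5 as its alkoxide. The C18 ester is then the only acyl acceptor, so F5 closes to 3-[(1R,2R,5S,8R)-1-[2-(tert-butyldiphenylsilyloxy)ethyl]-2-methyl-7-oxo-5-(prop-1-en-2-yl)-6-oxabicyclo[3.2.1]octan-8-yl]propanoic acid F6. Me3SiCHN2 then gives 26.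

3. Step 17. The freshly released C11 hydroxyl may take the acyl group from the bridged lactone (translactonisation to a spiro γ-butyrolactone) during or after desilylation. The fallback sets out from 26 and returns at 28, exchanging the silyl ether directly for a sulfonate. Treatment with p-toluenesulfonyl fluoride and DBU (cat.) in MeCN at rt, a base-catalysed silyl-to-sulfonyl interconversion of alkyl silyl ethers, sulfonylates the oxygen as it is unmasked and gives methyl 3-[(1R,2R,5S,8R)-2-methyl-7-oxo-5-(prop-1-en-2-yl)-1-[2-(tosyloxy)ethyl]-6-oxabicyclo[3.2.1]octan-8-yl]propanoate F7. Finkelstein displacement (NaI, acetone, 50 °C) then gives iodide 28.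

**Further compounds**

F1 | step 10 | trimethylsilyl (1R,2R,5R,6R)-6-[3-(benzyloxy)propyl]-2-methyl-5-(triethylsilyloxy)cyclohex-3-ene-1-carboxylate | C[Si](C)(C)OC(=O)[C@@H]1[C@H](C)C=C[C@@H](O[Si](CC)(CC)CC)[C@@H]1CCCOCc1ccccc1
F2 | step 10 | (1R,2R,5R,6R)-6-[3-(benzyloxy)propyl]-2-methyl-5-(triethylsilyloxy)cyclohex-3-ene-1-carboxylic acid | OC(=O)[C@@H]1[C@H](C)C=C[C@@H](O[Si](CC)(CC)CC)[C@@H]1CCCOCc1ccccc1
F3 | step 16 | methyl (1R,2R,6R)-1-[2-(tert-butyldiphenylsilyloxy)ethyl]-6-(3-hydroxypropyl)-2-methyl-5-oxocyclohexane-1-carboxylate | COC(=O)[C@]1(CCO[Si](c2ccccc2)(c2ccccc2)C(C)(C)C)[C@H](C)CCC(=O)[C@@H]1CCCO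
F4 | step 16 | methyl (1R,2R,6R)-6-(2-carboxyethyl)-1-[2-(tert-butyldiphenylsilyloxy)ethyl]-2-methyl-5-oxocyclohexane-1-carboxylate | COC(=O)[C@]1(CCO[Si](c2ccccc2)(c2ccccc2)C(C)(C)C)[C@H](C)CCC(=O)[C@@H]1CCC(=O)O
F5 | step 16 | methyl (1R,2R,5S,6R)-6-(2-carboxyethyl)-1-[2-(tert-butyldiphenylsilyloxy)ethyl]-5-hydroxy-2-methyl-5-(prop-1-en-2-yl)cyclohexane-1-carboxylate | C=C(C)[C@]1(O)CC[C@@H](C)[C@@](CCO[Si](c2ccccc2)(c2ccccc2)C(C)(C)C)(C(=O)OC)[C@H]1CCC(=O)O
F6 | step 16 | 3-[(1R,2R,5S,8R)-1-[2-(tert-butyldiphenylsilyloxy)ethyl]-2-methyl-7-oxo-5-(prop-1-en-2-yl)-6-oxabicyclo[3.2.1]octan-8-yl]propanoic acid | C=C(C)[C@@]12CC[C@@H](C)[C@@](CCO[Si](c3ccccc3)(c3ccccc3)C(C)(C)C)(C(=O)O1)[C@H]2CCC(=O)O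
F7 | step 17 | methyl 3-[(1R,2R,5S,8R)-2-methyl-7-oxo-5-(prop-1-en-2-yl)-1-[2-(tosyloxy)ethyl]-6-oxabicyclo[3.2.1]octan-8-yl]propanoate | C=C(C)[C@@]12CC[C@@H](C)[C@@](CCOS(=O)(=O)c3ccc(C)cc3)(C(=O)O1)[C@H]2CCC(=O)OC
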